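There were 4 questions, two on green and two on ochre, and each flask was charged with nearly equal amounts of starting complex and incoming ligand.

| setting | south-east | south-west | north-east | green | ochre |
|---|---|---|---|---|---|
| starting complex | 8.5 mM | 13 mM | 17 mM | 17 mM | 17 mM |
| incoming ligand | 17.9 mM | 17.9 mM | 17.9 mM | 17.9 mM | 17.9 mM |
| leaving ligand | 17 mM | 17 mM | 26 mM | 17.0 mM | 17.0 mM |
| capture agent | 1.7 mM | 1.7 mM | 1.7 mM | 1.70 mM | 1.70 mM |
| temperature | 30 °C | 45 °C | 30 °C | 55 °C | 35 °C |
| remark | run made earlier | run made earlier | run made earlier |  |  |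
| time |  |  |  | 1.0 h | 1.0 h |

| run | time / min | complex with three exchanged / % | trapped intermediate / % | starting complex / % | complex with two exchanged / % | complex with one exchanged / % |
|---|---|---|---|---|---|---|
| south-east | 8.00 | 0 | 0.5 | 80.9 | 0 | 18.0 |
| south-east | 15.0 | 0 | 0 | 68.6 | 1.7 | 28.5 |
| south-east | 25.0 | 1.2 | 0.1 | 54.6 | 3.2 | 40.6 |
| south-east | 30.0 | 5.0 | 1.7 | 50.1 | 2.8 | 42.2 |
| south-east | 40.0 | 3.9 | 0 | 39.8 | 4.3 | 49.3 |
| south-east | 50.0 | 9.2 | 0.6 | 34.5 | 4.1 | 48.7 |
| south-east | 60.0 | 11.1 | 1.6 | 31.4 | 4.2 | 52.1 |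
| south-west | 3.00 | 0.9 | 1.2 | 80.3 | 0 | 17.7 |
| south-west | 5.00 | 2.2 | 0.7 | 70.5 | 2.6 | 26.4 |
| south-west | 8.00 | 0 | 0 | 60.9 | 1.8 | 33.6 |
| south-west | 10.0 | 0.6 | 0.6 | 55.1 | 1.9 | 39.1 |
| south-west | 15.0 | 0.9 | 0.3 | 47.1 | 4.5 | 47.1 |
| south-west | 25.0 | 3.1 | 1.7 | 32.8 | 7.2 | 56.8 |
| south-west | 40.0 | 3.3 | 3.0 | 24.0 | 7.6 | 61.5 |
| north-east | 12.0 | 0.2 | 0.9 | 74.4 | 2.7 | 24.0 |
| north-east | 25.0 | 2.4 | 0 | 58.6 | 2.6 | 34.7 |
| north-east | 40.0 | 1.8 | 0.8 | 48.6 | 4.1 | 43.4 |
| north-east | 50.0 | 2.5 | 0 | 45.8 | 2.8 | 46.9 |
| north-east | 60.0 | 3.8 | 1.7 | 41.6 | 5.8 | 50.1 |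

(each reading ± 1 percentage point)

- the numbers in the tables scatter by 1 percentage point (one standard deviation)
- a reading or a percentage of complex with three exchanged counts all its forms, free or not

- which of these there is most of at the end, counted by the starting complex in it, green (trapped intermediate / complex with two exchanged / starting complex / complex with one exchanged / complex with three exchanged)
- which of these there is most of at the end, counted by the starting complex in it, ochre (trapped intermediate / complex with two exchanged / starting complex / complex with one exchanged / complex with three exchanged)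
- amount of the one of these that there is most of at the end, in percent of the starting complex charged, green
- amount of the one of these that there is most of at the end, in percent of the starting complex charged, ochre

I took the rate as k[starting complex][incoming ligand]. With equal charges the two concentrations stay nearly equal, so the integrated second-order rate law reads: charge/[starting complex] = 1 + k × charge × time. I called k × charge × time the clock number, and the fraction of starting complex left is then 1/(1 + clock number).

The north-east table suited this, since its charges were also close. Its row at 12.0 min gave k = 0.00169 mM⁻¹ min⁻¹, and the row at 25.0 min gave 0.00166 mM⁻¹ min⁻¹, which agrees. The row at 40.0 min gave 0.00156 mM⁻¹ min⁻¹, and the row at 60.0 min gave 0.00138 mM⁻¹ min⁻¹, which is less. So I kept the second row as the early reading at 30 °C, before that fall set in.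

The south-west charges were unequal, so there I used the unequal form of the same integration, and its row at 10.0 min gave 0.00411 mM⁻¹ min⁻¹. The two readings gave an activation energy of 48.4 kJ mol⁻¹, hence 0.00227 mM⁻¹ min⁻¹ for ochre and 0.00718 mM⁻¹ min⁻¹ for green.

The clock number 2.32 for ochre and 7.32 for green left 30.2% and 12.0% of the starting complex. The last north-east row put 85.8% of the converted complex in complex with one exchanged. Holding that share, I reckoned 59.9% of it in ochre and 75.5% in green, more than the starting complex left in each.

The forecast also named complex with one exchanged for both flasks, but at 60% in green and 53% in ochre, lower than my figures. Its grounds held “a weak reverse reaction, K about 20–30”, with starting complex about 27% in green, where I had 12.0%.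

Green gave complex with one exchanged at 69.2%, and ochre gave complex with one exchanged at 53.4%.

    complex with one exchanged + incoming ligand ⇌ leaving ligand + complex with two exchanged (K = 0.780, k = 0.0161 M⁻¹ s⁻¹, Ea = 50.0 kJ mol⁻¹, ΔH = −31.0 kJ mol⁻¹)
    complex with three exchanged + incoming ligand ⇌ idle adduct, settled at all times (K = 214 M⁻¹, ΔH = −30.0 kJ mol⁻¹)
    starting complex + incoming ligand ⇌ leaving ligand + complex with one exchanged (K = 57.7, k = 0.0371 M⁻¹ s⁻¹, Ea = 52.0 kJ mol⁻¹, ΔH = −18.0 kJ mol⁻¹)
    starting complex + complex with three exchanged → side product (k = 0.0281 M⁻¹ s⁻¹, Ea = 59.0 kJ mol⁻¹)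
    complex with one exchanged + capture agent → trapped intermediate (k = 0.00825 M⁻¹ s⁻¹, Ea = 55.0 kJ mol⁻¹)
    complex with two exchanged + incoming ligand ⇌ leaving ligand + complex with three exchanged (K = 2.30, k = 0.176 M⁻¹ s⁻¹, Ea = 66.0 kJ mol⁻¹, ΔH = −53.0 kJ mol⁻¹)
    (constants at 35 °C)

Green held 69.2% of complex with one exchanged and, with the difference in temperature taken away, 53.4%, so that difference gave the gap of 16 percentage points to ochre; it took the clock number from 2.32 to 7.32. The starting complex stood above the reckoning in ochre, at 34.4% against 30.2%, and in green, at 19.3% against 12.0%. Ochre read at 2.5 h has a clock number of 5.79, which leaves 14.7%. That flask held 21.9% of starting complex, with 63.4% of complex with one exchanged.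

The runs come from a simulation with made-up constants, and the scatter is random.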